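Isomer of the product per target, summed over the winter run, was the first ratio I took.

| flask | solid substrate | reagent | temperature | remark | time |
|---|---|---|---|---|---|
| winter | 0.50 M | 1.5 equiv | 80 °C | run made earlier |  |
| elm | 1.0 M | 1.50 equiv | 80 °C |  | 20 min |
| birch | 1.0 M | 1.50 equiv | 60 °C |  | 20 min |
| maple | 1.0 M | 1.50 equiv | 20 °C |  | 20 min |
| cedar | 1.0 M | 1.50 equiv | 40 °C |  | 20 min |

winter run (percent of the solid substrate charged)

| time / min | target / % | isomer of the product / % |
|---|---|---|
| 0.500 | 0 | 0 |
| 1.50 | 0.5 | 0 |
| 3.00 | 2.0 | 0.6 |
| 4.00 | 3.2 | 0 |
| 6.00 | 5.4 | 0.3 |

(each reading ± 0.3 percentage points)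

- solid substrate is a solid; its amount is given per volume of the solution
- at the start none of the solid substrate is in solution
- what has only dissolved of solid substrate counts as not reacted
- the earlier runs do not show what temperature does; that part of a forecast is a guess

- the flask with the highest share of target in all that became target or isomer of the product or second isomer ("all alike" if they lie within 1.5 percentage points) (elm / birch / maple / cedar / all alike)
- share of target in all that became target or isomer of the product or second isomer, elm
- share of target in all that became target or isomer of the product or second isomer, birch
- share of target in all that became target or isomer of the product or second isomer, maple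
- share of target in all that became target or isomer of the product or second isomer, cedar

The readings came to 0.900 % of the charge as isomer of the product against 11.1 % as target. I kept the quotient as the isomer ratio, isomer of the product formed per target (a selectivity factor), 0.0811. If both products form from the same partners with the same order, that ratio does not depend on time or charge, and the lag and the dilution drop out. So the winter run could speak for elm, which has the same temperature.

Next came the balance. Per part of target, the products come to one part, plus the ratio, plus the second isomer per target. That last term was never read, so setting it to nothing gave a ceiling on elm's share, 92.5 %.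

The weak link was the numerator. A scatter of 0.3 percentage points on each of 5 readings makes 0.671 % on the sum, so I reforged the ratio as 0.0811 give or take 0.0604, and because a ceiling has to hold at the low end of that range, I raised it to 98.0 %. I committed to elm lying below that ceiling by whatever second isomer formed, and I named no winner, since temperature was a guess.

The forecast differed: it named maple, with elm at 90 % (78 % to 96 %), birch at 92 % (80 % to 97 %), maple at 96 % (82 % to 100 %) and cedar at 94 % (81 % to 99 %), holding that “Cooler flasks should favour the lower-barrier path”.

The simulation gave elm 36.2 %, birch 36.5 %, maple 37.1 % and cedar 36.8 %, so the answer is all alike.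

    starting material + reagent → target (k = 3.80 × 10⁻⁴ M⁻¹ s⁻¹, Ea = 85.0 kJ mol⁻¹)
    starting material → decomposition product (k = 6.60 × 10⁻⁷ s⁻¹, Ea = 129 kJ mol⁻¹)
    starting material + reagent → isomer of the product (k = 3.00 × 10⁻⁵ M⁻¹ s⁻¹, Ea = 77.0 kJ mol⁻¹)
    solid substrate ⇌ starting material, rate k4*(cs4 - [starting material]) while solid is left; crystals form when [starting material] > cs4 (solubility = 0.430 M, k = 0.00110 s⁻¹)
    starting material + reagent → second isomer (k = 6.30 × 10⁻⁴ M⁻¹ s⁻¹, Ea = 86.0 kJ mol⁻¹)
    (constants at 60 °C)

Elm's 36.2 % lay under my ceiling of 98.0 %. With my ratio in the balance, elm's second isomer per target had to be 1.68, and the table's 27.1 % over 16.0 % at 20.0 min makes 1.69. The neighbour of maple, charged with 0.380 equiv of reagent, made a quarter of maple's target, 0.0502 % against 0.197 %. My ratio belonged to 80 °C, so I did not carry it to 20 °C; maple's own isomer of the product per target, 0.117, and second isomer per target, 1.58, gave 37.1 % in the same balance, and the neighbour stood at 37.1 %.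

The readings stem from a simulated flask from invented constants; noise was put on by code.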